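**Plan**

1. Locants are those of the target skeleton and are kept for every intermediate: C1 quaternary C–CH3, C2 CHOH, C3 CH2, C4 C(OH)iPr, C5 ring-fusion CH, C6 CH–O-ester, C7 CH2, C8(CH3)=C9, C10 CH2; β is the face of the C1 methyl.
2. Retrosynthesis: cut the C6 ester; cut the ring-fusion bond C1–C5 by moving C1 back to C6 (retro-pinacol), which turns the cyclopentane/cycloheptene pair into a cis-decalin; cut that decalin at C1–C10 and C6–C7 into thymoquinone and isoprene.
3. Enabling feature: C6, the oxygen-bearing carbon of the seven-membered ring, is bonded to ring-fusion C5, and quaternary C1 is the other fusion atom. With C6 as a tertiary carbinol bonded to C1 and a leaving group on C5, a 1,2-shift of C1 from C6 to C5 closes the five-membered ring (C1–C5), enlarges six-membered ring B to the cycloheptene and unveils the C6 carbonyl.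
4. Forward: the Diels–Alder reaction gives a decalin with all 15 skeletal carbons (ring B is the future seven-membered ring); ring A is oxidised at C4, C2, C5 and C6; the shift makes both target rings at once; C6 reduction, acylation and desilylation finish.
5. Stereochemistry: C1 comes from the catalytic asymmetric Diels–Alder reaction; C4 from epoxidation on the convex face of the cis-fused adduct; the C4 hydroxyl then directs C2 (anti reduction), C5/C6 (syn dihydroxylation) and finally C6 (anti reduction); C5 of the target arises by inversion in the stereospecific shift.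

Key step: step 10

The BINOL–titanium catalyst of step 1 is used as whichever antipode gives the enantiomer 3 shown.

**Route**

Step 1
Reactants: 1 thymoquinone (2-isopropyl-5-methyl-1,4-benzoquinone); 2 isoprene (2-methylbuta-1,3-diene)
Product: 3 (4aR,8aS)-2-isopropyl-4a,7-dimethyl-4a,5,8,8a-tetrahydronaphthalene-1,4-dione (cis-fused; C1–CH3 and C6–H cis; C2 and C5 ketones, C3=C4, C8=C9)
Conditions: TiCl2(OiPr)2 (10 mol%), BINOL (10 mol%, the antipode that gives the 4aR,8aS adduct), 4 Å MS, isoprene (3 equiv), CH2Cl2, −30 °C
Reagents that add atoms: none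
Why: Lewis-acid-catalysed endo Diels–Alder reaction at the less hindered, methyl-bearing C=C of the quinone, in which titanium on the carbonyl next to the C–CH3 carbon makes the unsubstituted olefin carbon the electrophilic terminus so that C1 of isoprene bonds there (1,4-related methyls, "para" rule), while the chiral BINOL–titanium complex selects the quinone face and so sets C1 (and, cis to it, the temporary C6–H).

Step 2
Reactants: 3 cis-decalin enedione
Product: 4 C3,C4-epoxide of 3 (epoxide oxygen β, cis to C1–CH3 and C6–H; C2 and C5 ketones)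
Conditions: 30% H2O2, Na2CO3 (0.2 equiv), MeOH–THF, 0 °C, short reaction time
Reagents that add atoms: hydrogen peroxide, OO
Why: Weitz–Scheffer nucleophilic epoxidation is selective for the electron-poor enedione C3=C4 over C8=C9, and hydroperoxide attacks the convex face of the cis-fused bicycle (the face of C1–CH3 and C6–H, away from ring B), which sets the C4–O bond cis to the C1 methyl.

Step 3
Reactants: 4 epoxy-dione
Product: 6 C5 enol triflate of 4 (C5(OTf)=C6; C2 ketone and C3,C4-epoxide retained), via potassium enolate 5 (not isolated)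
Conditions: KN(SiMe3)2 (1.1 equiv), THF, −78 °C; then PhNTf2 (1.2 equiv), −78 → 0 °C
Reagents that add atoms: N-phenylbis(trifluoromethanesulfonimide), O=S(=O)(N(c1ccccc1)S(=O)(=O)C(F)(F)F)C(F)(F)F
Why: C6–H is the only enolisable hydrogen (C1 is quaternary, C3 and C4 are epoxide carbons), so kinetic deprotonation and O-sulfonylation give a single enol triflate, and the C6 stereocentre, which has done its work by enforcing the cis fusion in step 2, is erased.

Step 4
Reactants: 6 epoxy ketone enol triflate
Product: 7 β-hydroxy ketone (C2 ketone, C3 CH2, C4 tertiary OH β with iPr α, C5(OTf)=C6)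
Conditions: SmI2 (2.5 equiv), THF–MeOH, −90 °C
Reagents that add atoms: none
Why: Reductive opening of an α,β-epoxy ketone by SmI2: the C2 ketyl cleaves the adjacent C3–O bond and the resulting samarium enolate is protonated by methanol, so the C4–O bond and its configuration are untouched.

Step 5
Reactants: 7 β-hydroxy ketone
Product: 8 anti-1,3-diol (C2–OH α, C4–OH β; C5(OTf)=C6)
Conditions: Me4NBH(OAc)3 (5 equiv), MeCN–AcOH (1:1), −30 °C
Reagents that add atoms: none
Why: Evans–Saksena reduction: the C4 alkoxy(acetoxy)borohydride delivers hydride intramolecularly to the β face of the C2 carbonyl, giving the 1,3-anti diol with C2–OH α (trans to the C1 methyl).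

Step 6
Reactants: 8 diol
Product: 9 C2 tert-butyldimethylsilyl ether of 8 (C4–OH free)
Conditions: TBSOTf (1.1 equiv), 2,6-lutidine, CH2Cl2, −78 °C
Reagents that add atoms: tert-butyldimethylsilyl triflate, CC(C)(C)[Si](C)(C)OS(=O)(=O)C(F)(F)F
Why: Silylation discriminates the secondary C2 hydroxyl from the hindered tertiary C4 hydroxyl, which has to stay free as directing group for step 8.

Step 7
Reactants: 9 enol triflate
Product: 10 tertiary allylic alcohol (C4–OH β, C5H=C6, C2–OTBS α, C8=C9)
Conditions: Pd(OAc)2 (5 mol%), PPh3 (10 mol%), HCO2H, n-Bu3N, DMF, 60 °C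
Reagents that add atoms: none
Why: Palladium-catalysed formate reduction of an enol triflate (oxidative addition, formate-to-hydride decarboxylation, reductive elimination) replaces OTf by H and leaves the trisubstituted C8=C9 alkene and the silyl ether untouched.

Step 8
Reactants: 10 allylic alcohol
Product: 12 cis-decalin triol (C4–OH, C5–OH and C6–OH all β, cis to C1–CH3; C2–OTBS α), via osmate ester 11 (not isolated)
Conditions: OsO4 (1.05 equiv), TMEDA (1.1 equiv), CH2Cl2, −78 °C; then aq. Na2SO3, THF, reflux
Reagents that add atoms: osmium tetroxide, O=[Os](=O)(=O)=O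
Why: Hydroxyl-directed dihydroxylation with the OsO4·TMEDA complex: in the favoured half-chair (iPr, OTBS and C1–CH3 pseudo-equatorial, C10 pseudo-axial on the α face) the pseudo-axial C4–OH hydrogen-bonds the reagent and delivers both oxygens to the β face of C5=C6, faster than the undirected C8=C9 reacts, which makes C5–OH and C6–OH cis to each other, to C4–OH and to the C1 methyl (cis-decalin).

Step 9
Reactants: 12 triol
Product: 13 C5 mesylate of 12 (OMs β; C4–OH and C6–OH free)
Conditions: MsCl (1.2 equiv), Et3N, CH2Cl2, −20 → 0 °C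
Reagents that add atoms: methanesulfonyl chloride, CS(=O)(=O)Cl
Why: Sulfonylation via sulfene takes place only at the secondary C5 hydroxyl, the two flanking hydroxyls being tertiary, and no epoxide can form afterwards because both neighbours are cis to the mesylate.

Step 10
Reactants: 13 cis-decalin diol mesylate
Product: 14 trans-fused hydroazulenone (2α-(tert-butyldimethylsilyloxy)-4β-hydroxydauc-8-en-6-one; C5–H α, C1–CH3 β)
Conditions: Et3Al (3.5 equiv), CH2Cl2, −78 → 0 °C; Rochelle-salt work-up at 0 °C
Reagents that add atoms: none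
Why: Et3Al converts both tertiary hydroxyls into aluminium alkoxides (ethane is lost) and, as a Lewis acid, loosens the equatorial C5–OMs bond; the lone pair on O6 then pushes the antiperiplanar C6–C1 σ-bond over to C5 as mesylate leaves, so that C6 becomes the ketone. The closest known reaction type is the pinacol-type (semipinacol) rearrangement of cis-1,2-diol monosulfonates, used to turn decalin diol monosulfonates into hydroazulenones and, in its organoaluminium form, for stereospecific 1,2-shifts of 2-sulfonyloxy alcohols. The five-membered ring is closed by a 1,2-alkyl shift that contracts ring A (C1–C6 becomes C1–C5) while ring B grows from six to seven members, so the closure is a ring contraction coupled to a ring expansion, not an exo or endo attack. C5 is the only new stereocentre and is set by inversion (C1 enters anti to the departing mesylate), which puts H5 on the face opposite to the C1 methyl (trans ring fusion), while C1 migrates with retention and C2 and C4 are untouched. The step needs C1 to migrate, not C7 or C3: in the only low-energy chair of ring A (iPr, OTBS, C1–CH3, OMs and C7 equatorial; C10, O4 and O6 axial) the C6–C7 bond is gauche to C–OMs and cannot move, epoxide closure is impossible because both flanking oxygens are cis to the mesylate, and of the two antiperiplanar ring bonds the one to the fully substituted C1 should migrate in preference to the one to the C3 methylene. The aluminium chelate of the product aldol (O4–Al–O6) protects it from retro-aldol cleavage until the cold work-up.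

Step 11
Reactants: 14 β-hydroxy ketone
Product: 15 2α-(tert-butyldimethylsilyloxy)dauc-8-ene-4β,6α-diol
Conditions: Me4NBH(OAc)3 (5 equiv), MeCN–AcOH (1:1), −30 °C
Reagents that add atoms: none
Why: Evans–Saksena reduction again: the C4 hydroxyl delivers hydride to the β face of the C6 carbonyl to give the 1,3-anti diol (C6–OH α), which also removes the β,γ-unsaturated ketone before it can isomerise.

Step 12
Reactants: 16 4-hydroxybenzoic acid
Product: 18 4-[(tert-butyldimethylsilyl)oxy]benzoic acid, via silyl ester 17 (not isolated)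
Conditions: TBSCl (2.3 equiv), imidazole, DMF, rt; then AcOH–THF–H2O (3:1:1), rt
Reagents that add atoms: tert-butyldimethylsilyl chloride, CC(C)(C)[Si](C)(C)Cl
Why: Both hydroxyl groups are silylated and the far more labile silyl ester is then hydrolysed selectively, leaving the aryl silyl ether.

Step 13
Reactants: 15 diol; 18 4-[(tert-butyldimethylsilyl)oxy]benzoic acid
Product: 19 bis-silyl ether of the target (C6 4-(TBSO)benzoate, C2–OTBS, C4–OH free)
Conditions: DCC (1.5 equiv), DMAP (0.5 equiv), CH2Cl2, rt
Reagents that add atoms: none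
Why: Steglich esterification acylates the only secondary hydroxyl (C6–OH), the tertiary C4–OH being unreactive towards the acylpyridinium intermediate.

Step 14
Reactants: 19 bis-silyl ether
Product: 20 target
Conditions: Bu4NF (3 equiv), AcOH (3 equiv), THF, 0 °C → rt
Reagents that add atoms: none
Why: Buffered fluoride cleaves the aryl and the secondary alkyl silyl ether in one operation without acyl migration or ester cleavage.

**Compound list**

1 | thymoquinone | CC1=CC(=O)C(C(C)C)=CC1=O | starting material
2 | isoprene | C=CC(C)=C | starting material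
3 | (4aR,8aS)-2-isopropyl-4a,7-dimethyl-4a,5,8,8a-tetrahydronaphthalene-1,4-dione (cis-fused) | CC1=CC[C@@]2(C)C(=O)C=C(C(C)C)C(=O)[C@H]2C1 | intermediate
4 | C3,C4-β-epoxide of 3 | CC1=CC[C@@]2(C)C(=O)[C@@H]3O[C@]3(C(C)C)C(=O)[C@H]2C1 | intermediate
5 | potassium C5–C6 enolate of 4 | CC1=CC[C@@]2(C)C(=O)[C@@H]3O[C@]3(C(C)C)C([O-])=C2C1.[K+] | intermediate (not isolated)
6 | C5 enol triflate of 4 | CC1=CC[C@@]2(C)C(=O)[C@@H]3O[C@]3(C(C)C)C(OS(=O)(=O)C(F)(F)F)=C2C1 | intermediate
7 | β-hydroxy ketone (C2 ketone, C4–OH β, C5 enol triflate) | CC1=CC[C@@]2(C)C(=O)C[C@@](O)(C(C)C)C(OS(=O)(=O)C(F)(F)F)=C2C1 | intermediate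
8 | anti-diol (C2–OH α, C4–OH β, C5 enol triflate) | CC1=CC[C@@]2(C)[C@@H](O)C[C@@](O)(C(C)C)C(OS(=O)(=O)C(F)(F)F)=C2C1 | intermediate
9 | C2 TBS ether of 8 | CC1=CC[C@@]2(C)[C@@H](O[Si](C)(C)C(C)(C)C)C[C@@](O)(C(C)C)C(OS(=O)(=O)C(F)(F)F)=C2C1 | intermediate
10 | allylic alcohol (C4–OH β, C5H=C6, C2–OTBS α) | CC1=CC[C@@]2(C)[C@@H](O[Si](C)(C)C(C)(C)C)C[C@@](O)(C(C)C)C=C2C1 | intermediate
11 | C5,C6-β-osmate ester of 10 (hexavalent osmium, TMEDA complex) | CC1=CC[C@@]2(C)[C@@H](O[Si](C)(C)C(C)(C)C)C[C@@](O)(C(C)C)[C@@H]3O[Os](=O)(=O)O[C@]23C1.CN(C)CCN(C)C | intermediate (not isolated)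
12 | cis-decalin triol (C4–OH, C5–OH, C6–OH all β; C2–OTBS α) | CC1=CC[C@@]2(C)[C@@H](O[Si](C)(C)C(C)(C)C)C[C@@](O)(C(C)C)[C@H](O)[C@@]2(O)C1 | intermediate
13 | C5 mesylate of 12 | CC1=CC[C@@]2(C)[C@@H](O[Si](C)(C)C(C)(C)C)C[C@@](O)(C(C)C)[C@H](OS(C)(=O)=O)[C@@]2(O)C1 | intermediate
14 | 2α-(tert-butyldimethylsilyloxy)-4β-hydroxydauc-8-en-6-one (trans-fused, 5α-H) | CC1=CC[C@]2(C)[C@@H](C(=O)C1)[C@](O)(C(C)C)C[C@@H]2O[Si](C)(C)C(C)(C)C | intermediate
15 | 2α-(tert-butyldimethylsilyloxy)dauc-8-ene-4β,6α-diol | CC1=CC[C@]2(C)[C@@H]([C@@H](O)C1)[C@](O)(C(C)C)C[C@@H]2O[Si](C)(C)C(C)(C)C | intermediate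
16 | 4-hydroxybenzoic acid | O=C(O)c1ccc(O)cc1 | starting material
17 | tert-butyldimethylsilyl 4-[(tert-butyldimethylsilyl)oxy]benzoate | CC(C)(C)[Si](C)(C)OC(=O)c1ccc(O[Si](C)(C)C(C)(C)C)cc1 | intermediate (not isolated)
18 | 4-[(tert-butyldimethylsilyl)oxy]benzoic acid | O=C(O)c1ccc(O[Si](C)(C)C(C)(C)C)cc1 | intermediate
19 | bis-silyl ether of the target (C6 4-(TBSO)benzoate, C2–OTBS) | CC1=CC[C@]2(C)[C@@H]([C@@H](OC(=O)c3ccc(O[Si](C)(C)C(C)(C)C)cc3)C1)[C@](O)(C(C)C)C[C@@H]2O[Si](C)(C)C(C)(C)C | intermediate
20 | target | CC1=CC[C@]2(C)[C@@H]([C@@H](OC(=O)c3ccc(O)cc3)C1)[C@](O)(C(C)C)C[C@@H]2O | target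

**Step count**

Total step count: 14. Longest linear sequence: 13 steps (steps 1–11, 13 and 14; step 12 is a one-step branch).

**Steps most likely to fail**

Step 10 (key step). The shift may be misdirected: the O4 alkoxide can push the C4–C3 ring bond, which is also antiperiplanar to the mesylate, instead of O6 pushing C6–C1; the product aldol may also open by retro-aldol cleavage if the work-up is not cold. The fallback sets out from 13 and returns at 14. Et3SiOTf and 2,6-lutidine at −78 °C silylate the less hindered tertiary hydroxyl (C4–OH; C6–OH is flanked by quaternary C1) to give the 4-O-triethylsilyl ether of mesylate 13 F1, in which only O6 can drive a shift. Et3Al then gives the 4-O-triethylsilyl ether of ketone 14 F2, and PPTS in MeOH removes the triethylsilyl group to give 14.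

Step 8. The osmylation may be too slow at the trisubstituted alkene that lies between two fully substituted carbons, so that site selectivity is lost to the undirected C8=C9 bond. The fallback sets out from 10 and returns at 12. VO(acac)2 (cat.) and t-BuOOH in CH2Cl2 give, under direction of the C4 hydroxyl and with complete selectivity for the allylic alcohol, the 5β,6β-epoxide of 10 F3. CO2 (10 bar) with Bu4NBr (cat.) at 90 °C converts it with overall retention (bromide opens at C5, the carbonate oxygen closes at C5) into the cis-fused 5,6-cyclic carbonate of 12 F4. K2CO3 in MeOH then releases triol 12.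

Step 1. Enantioface discrimination may be insufficient, and the orientation may leak to the other regioisomer, in the cycloaddition of a dialkylquinone with an unactivated diene. The fallback sets out from 1 and 2 and returns at 8. SnCl4 in CH2Cl2 at −78 °C gives racemic 3, which is taken through steps 2–5 to racemic 8. Esterification of the C2 hydroxyl with (S)-O-methylmandelic acid (DCC, DMAP) gives two diastereomers, the (S)-O-methylmandelate of 8 F5 and the (S)-O-methylmandelate of the enantiomer of 8 F6, which are separated by chromatography. iBu2AlH in CH2Cl2 at −78 °C cleaves F5 to 8.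

**Further compounds**

F1 | step 10 | 4-O-triethylsilyl ether of mesylate 13 | CC1=CC[C@@]2(C)[C@@H](O[Si](C)(C)C(C)(C)C)C[C@@](O[Si](CC)(CC)CC)(C(C)C)[C@H](OS(C)(=O)=O)[C@@]2(O)C1
F2 | step 10 | 4-O-triethylsilyl ether of ketone 14 | CC1=CC[C@]2(C)[C@@H](C(=O)C1)[C@](O[Si](CC)(CC)CC)(C(C)C)C[C@@H]2O[Si](C)(C)C(C)(C)C
F3 | step 8 | 5β,6β-epoxide of 10 | CC1=CC[C@@]2(C)[C@@H](O[Si](C)(C)C(C)(C)C)C[C@@](O)(C(C)C)[C@@H]3O[C@]23C1
F4 | step 8 | 5,6-cyclic carbonate of 12 | CC1=CC[C@@]2(C)[C@@H](O[Si](C)(C)C(C)(C)C)C[C@@](O)(C(C)C)[C@@H]3OC(=O)O[C@]23C1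
F5 | step 1 | (S)-O-methylmandelate of 8 | CC1=CC[C@@]2(C)[C@@H](OC(=O)[C@@H](OC)c3ccccc3)C[C@@](O)(C(C)C)C(OS(=O)(=O)C(F)(F)F)=C2C1
F6 | step 1 | (S)-O-methylmandelate of the enantiomer of 8 | CC1=CC[C@]2(C)[C@H](OC(=O)[C@@H](OC)c3ccccc3)C[C@](O)(C(C)C)C(OS(=O)(=O)C(F)(F)F)=C2C1
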